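**Retrosynthetic overview**
The target is 5'-hydroxyphylloquinone (side chain numbered C1'–C16' from the ring). The plan rests on the C4'–C5' bond, which joins the allylic methylene C4' (next to the E C2'=C3' alkene) to the isolated secondary carbinol carbon C5'.
Last operations: the quinone of ring A is unmasked from its 1,4-dimethyl ether, and the C5'–OH comes from a C5'–B bond by retentive oxidation.
Key disconnection C4'–C5': 1,2-metallate rearrangement between the sparteine-lithiated carbamate of (3R,7R)-hexahydrofarnesol (C5' as carbenoid carbon) and an E allylic pinacol boronate carrying the protected naphthalene (C4' as migrating carbon).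
Fragments: the carbamate comes from farnesol (asymmetric hydrogenation sets C7' and C11'); the boronate comes from menadione by SN2' arylation of isoprene monoxide (sets the E alkene), acetylation and borylation.
No ring is formed at any stage; rings A and B come intact from menadione.

Key step: step 8

Assumption: (+)-sparteine free base of high enantiomeric purity and the chiral iridium catalyst are taken as purchasable.

**Step 1**
Reactants: 1 (2E,6E)-farnesol
Product: 2 (3R,7R)-3,7,11-trimethyldodecan-1-ol
Conditions: H2 (50 bar), [Ir(cod)(L*)][B(C6H3(CF3)2)4] (1 mol%; L* = one enantiomer of 2-phenyl-6,7-dihydro-5H-cyclopenta[b]pyridin-7-yl di(o-tolyl)phosphinite, antipode chosen for the 3R,7R product), CH2Cl2, rt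
Reagents that add atoms: none
Why: Iridium-catalysed asymmetric hydrogenation of trisubstituted alkenes with a chiral N,P ligand, in which the catalyst selects the enantioface of each E alkene, so the two like-substituted alkenes C2=C3 and C6=C7 are reduced in the same sense to 3R and 7R (the later C7' and C11'), while C10=C11 is saturated without creating a stereocentre.

**Step 2**
Reactants: 2 (3R,7R)-3,7,11-trimethyldodecan-1-ol
Product: 3 (3R,7R)-3,7,11-trimethyldodecyl N,N-diisopropylcarbamate
Conditions: i-Pr2NCOCl (1.2 equiv), Et3N (1.5 equiv), CH2Cl2, reflux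
Reagents that add atoms: N,N-diisopropylcarbamoyl chloride, CC(C)N(C(C)C)C(Cl)=O
Why: Carbamoylation of a primary alcohol (acyl substitution) installs the carbamate that later directs α-lithiation and serves as leaving group, with the remote stereocentres untouched.

**Step 3**
Reactants: 4 menadione
Product: 6 1,4-dimethoxy-2-methylnaphthalene, via menadiol 5 (not isolated)
Conditions: Na2S2O4, n-Bu4NBr (cat.), THF/H2O, rt, N2; then aq. KOH, Me2SO4, 0 °C to rt
Reagents that add atoms: dimethyl sulfate, COS(=O)(=O)OC
Why: One-pot reductive methylation, in which dithionite reduces the quinone to the hydroquinone and its phenoxides are O-methylated by dimethyl sulfate under phase transfer (Williamson ether synthesis) before air can reoxidise them.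

**Step 4**
Reactants: 6 1,4-dimethoxy-2-methylnaphthalene
Product: 7 2-bromo-1,4-dimethoxy-3-methylnaphthalene
Conditions: Br2 (1.05 equiv), CH2Cl2, 0 °C, dark
Reagents that add atoms: bromine, BrBr
Why: Electrophilic aromatic bromination occurs at C3, the only unsubstituted position of the electron-rich dimethoxy ring and ortho to a methoxy group.

**Step 5**
Reactants: 7 2-bromo-1,4-dimethoxy-3-methylnaphthalene; 8 isoprene monoxide (2-methyl-2-vinyloxirane)
Product: 10 (2E)-4-(1,4-dimethoxy-3-methylnaphthalen-2-yl)-2-methylbut-2-en-1-ol, via arylmagnesium bromide 9 (not isolated)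
Conditions: Mg, THF, reflux; then CuI (10 mol%), 8, THF, −30 to 0 °C; aq. NH4Cl
Reagents that add atoms: none
Why: Grignard formation followed by copper-catalysed SN2' opening of the vinyl oxirane, in which the arylcopper species attacks the unsubstituted vinyl terminus and the alkoxide leaves from the quaternary carbon, and the E alkene should result from the favoured s-trans conformer that places the CH2O group trans to the new C1'–C2' bond; no stereocentre is formed.

**Step 6**
Reactants: 10 (2E)-4-(1,4-dimethoxy-3-methylnaphthalen-2-yl)-2-methylbut-2-en-1-ol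
Product: 11 (2E)-4-(1,4-dimethoxy-3-methylnaphthalen-2-yl)-2-methylbut-2-enyl acetate
Conditions: Ac2O, pyridine, DMAP (cat.), CH2Cl2, rt
Reagents that add atoms: acetic anhydride, CC(=O)OC(C)=O
Why: DMAP-catalysed acetylation of the primary allylic alcohol (acyl transfer) turns the hydroxyl into a leaving group for π-allyl formation without touching the alkene.

**Step 7**
Reactants: 11 (2E)-4-(1,4-dimethoxy-3-methylnaphthalen-2-yl)-2-methylbut-2-enyl acetate; 12 bis(pinacolato)diboron
Product: 13 2-[(2E)-4-(1,4-dimethoxy-3-methylnaphthalen-2-yl)-2-methylbut-2-enyl]-4,4,5,5-tetramethyl-1,3,2-dioxaborolane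
Conditions: Pd2(dba)3 (2.5 mol%, zerovalent palladium), DMSO, 50 °C
Reagents that add atoms: none
Why: Miyaura-type borylation of an allylic acetate, in which oxidative addition gives a π-allylpalladium acetate, acetate-assisted transmetalation with B2pin2 and reductive elimination place boron on the less hindered CH2 terminus (C4'), and the syn π-allyl complex from the E acetate should be trapped faster than it isomerises, so the E alkene is kept.

**Step 8**
Reactants: 3 (3R,7R)-3,7,11-trimethyldodecyl N,N-diisopropylcarbamate; 13 2-[(2E)-4-(1,4-dimethoxy-3-methylnaphthalen-2-yl)-2-methylbut-2-enyl]-4,4,5,5-tetramethyl-1,3,2-dioxaborolane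
Product: 16 1,4-dimethoxy-2-methyl-3-[(2E,5S,7R,11R)-3,7,11,15-tetramethyl-5-(4,4,5,5-tetramethyl-1,3,2-dioxaborolan-2-yl)hexadec-2-enyl]naphthalene, via α-lithio carbamate 14 (not isolated), via boronate complex 15 (not isolated)
Conditions: 3 (1.3 equiv), (+)-sparteine (1.3 equiv), s-BuLi (1.25 equiv), Et2O, −78 °C, 5 h; 13 (1.0 equiv) in Et2O, −78 °C, 1 h; MgBr2·OEt2, Et2O, −78 °C to reflux; aq. NH4Cl
Reagents that add atoms: none
Why: Lithiation–borylation, a Matteson-type 1,2-metallate rearrangement: s-BuLi/(+)-sparteine removes the pro-R proton at C1 of 3 and gives the configurationally stable (R)-α-lithio carbamate 14, which adds to boron of 13 with retention to form boronate complex 15. On warming with MgBr2·OEt2 the allylic methylene C4' migrates from boron to C5' antiperiplanar to the departing carbamate, so C5' is inverted and the C4'–C5' bond forms; no ring is closed. The C5' stereocentre is set by reagent control (the diamine selects between the diastereotopic protons), which should override the remote C7' methyl centre; the sense is chosen so that retentive oxidation of the C–B bond later gives the 5'S carbinol, whereas (−)-sparteine would lead to the 5'R epimer. The step needs a σ 1,2-shift of the allyl group without allylic transposition: in tetracoordinate 15 boron has no vacant orbital for a 1,3-boratropic shift and C4' moves as the boron-bound carbon, so the E C2'=C3' alkene is carried through unchanged. Chemoselectivity rests on the order of events: the strong base meets only the saturated carbamate, and 14 should be captured by boron at −78 °C faster than it can deprotonate the C1' methylene of 13.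

**Step 9**
Reactants: 16 1,4-dimethoxy-2-methyl-3-[(2E,5S,7R,11R)-3,7,11,15-tetramethyl-5-(4,4,5,5-tetramethyl-1,3,2-dioxaborolan-2-yl)hexadec-2-enyl]naphthalene
Product: 17 (2E,5S,7R,11R)-1-(1,4-dimethoxy-3-methylnaphthalen-2-yl)-3,7,11,15-tetramethylhexadec-2-en-5-ol
Conditions: 30% H2O2, 2 M aq. NaOH, THF, 0 °C to rt
Reagents that add atoms: hydrogen peroxide, OO
Why: Oxidation of a secondary alkylboronic ester with alkaline hydrogen peroxide, in which hydroperoxide adds to boron and C5' migrates from boron to oxygen with retention to give the 5'S carbinol, while the arene, the trisubstituted alkene and the C7' and C11' centres are inert.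

**Step 10**
Reactants: 17 (2E,5S,7R,11R)-1-(1,4-dimethoxy-3-methylnaphthalen-2-yl)-3,7,11,15-tetramethylhexadec-2-en-5-ol
Product: 18 2-[(2E,5S,7R,11R)-5-hydroxy-3,7,11,15-tetramethylhexadec-2-enyl]-3-methylnaphthalene-1,4-dione (target)
Conditions: (NH4)2Ce(NO3)6 (2.5 equiv), MeCN/CH2Cl2/H2O, 0 °C, subdued light
Reagents that add atoms: water, O
Why: Oxidative demethylation of the 1,4-dimethoxyarene by (NH4)2Ce(NO3)6 (tetravalent cerium), in which two one-electron oxidations with ipso attack of water and loss of methanol give the 1,4-naphthoquinone, and short exposure at 0 °C should leave the secondary alcohol, the allylic positions and the three stereocentres untouched.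

**Compound list**
1 | (2E,6E)-farnesol | OC/C=C(\C)CC/C=C(\C)CCC=C(C)C | starting material
2 | (3R,7R)-3,7,11-trimethyldodecan-1-ol | OCC[C@H](C)CCC[C@H](C)CCCC(C)C | intermediate
3 | (3R,7R)-3,7,11-trimethyldodecyl N,N-diisopropylcarbamate | CC(C)N(C(C)C)C(=O)OCC[C@H](C)CCC[C@H](C)CCCC(C)C | intermediate
4 | menadione (2-methylnaphthalene-1,4-dione) | CC1=CC(=O)c2ccccc2C1=O | starting material
5 | menadiol (2-methylnaphthalene-1,4-diol), formed in the flask | Cc1cc(O)c2ccccc2c1O | intermediate
6 | 1,4-dimethoxy-2-methylnaphthalene | COc1cc(C)c(OC)c2ccccc12 | intermediate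
7 | 2-bromo-1,4-dimethoxy-3-methylnaphthalene | COc1c(C)c(Br)c(OC)c2ccccc12 | intermediate
8 | isoprene monoxide (2-methyl-2-vinyloxirane) | CC1(C=C)CO1 | starting material
9 | (1,4-dimethoxy-3-methylnaphthalen-2-yl)magnesium bromide, formed in the flask | COc1c(C)c([Mg]Br)c(OC)c2ccccc12 | intermediate
10 | (2E)-4-(1,4-dimethoxy-3-methylnaphthalen-2-yl)-2-methylbut-2-en-1-ol | COc1c(C)c(C/C=C(\C)CO)c(OC)c2ccccc12 | intermediate
11 | (2E)-4-(1,4-dimethoxy-3-methylnaphthalen-2-yl)-2-methylbut-2-enyl acetate | COc1c(C)c(C/C=C(\C)COC(C)=O)c(OC)c2ccccc12 | intermediate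
12 | bis(pinacolato)diboron | CC1(C)OB(OC1(C)C)B1OC(C)(C)C(C)(C)O1 | starting material
13 | 2-[(2E)-4-(1,4-dimethoxy-3-methylnaphthalen-2-yl)-2-methylbut-2-enyl]-4,4,5,5-tetramethyl-1,3,2-dioxaborolane | COc1c(C)c(C/C=C(\C)CB2OC(C)(C)C(C)(C)O2)c(OC)c2ccccc12 | intermediate
14 | (1R,3R,7R)-1-lithio-3,7,11-trimethyldodecyl N,N-diisopropylcarbamate, (+)-sparteine complex, formed in the flask | [Li][C@@H](OC(=O)N(C(C)C)C(C)C)C[C@H](C)CCC[C@H](C)CCCC(C)C | intermediate
15 | lithium boronate complex of 13 bearing the (1R,3R,7R)-1-(diisopropylcarbamoyloxy)-3,7,11-trimethyldodecyl group on boron, formed in the flask | [Li+].COc1c(C)c(C/C=C(\C)C[B-]2(OC(C)(C)C(C)(C)O2)[C@@H](OC(=O)N(C(C)C)C(C)C)C[C@H](C)CCC[C@H](C)CCCC(C)C)c(OC)c2ccccc12 | intermediate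
16 | 1,4-dimethoxy-2-methyl-3-[(2E,5S,7R,11R)-3,7,11,15-tetramethyl-5-(4,4,5,5-tetramethyl-1,3,2-dioxaborolan-2-yl)hexadec-2-enyl]naphthalene | COc1c(C)c(C/C=C(\C)C[C@@H](B2OC(C)(C)C(C)(C)O2)C[C@H](C)CCC[C@H](C)CCCC(C)C)c(OC)c2ccccc12 | intermediate
17 | (2E,5S,7R,11R)-1-(1,4-dimethoxy-3-methylnaphthalen-2-yl)-3,7,11,15-tetramethylhexadec-2-en-5-ol | COc1c(C)c(C/C=C(\C)C[C@@H](O)C[C@H](C)CCC[C@H](C)CCCC(C)C)c(OC)c2ccccc12 | intermediate
18 | 2-[(2E,5S,7R,11R)-5-hydroxy-3,7,11,15-tetramethylhexadec-2-enyl]-3-methylnaphthalene-1,4-dione | CC1=C(C/C=C(\C)C[C@@H](O)C[C@H](C)CCC[C@H](C)CCCC(C)C)C(=O)c2ccccc2C1=O | target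

**Totals**
Total step count: 10.
Longest linear sequence: 8 steps (menadione 4 to target 18: steps 3, 4, 5, 6, 7, 8, 9, 10).

**Steps most likely to fail**

1. Step 8 (lithiation–borylation). The deprotonation may be incomplete or poorly selective, which would give C5' epimers. The 1,2-shift of the allyl group may be slow, so that the boronate complex reverts or decomposes on warming. The organolithium may also deprotonate the doubly activated C1' methylene of 13.
Fallback (C1'–C2' bond made last, no boron chemistry): it sets out from alcohol 2 and arene 6 and rejoins the route at alcohol 17. Alcohol 2 is oxidised with Dess–Martin periodinane to (3R,7R)-3,7,11-trimethyldodecanal F1. Corey–Chaykovsky methylenation (Me3S+ I−, n-BuLi, THF) gives 2-[(2R,6R)-2,6,10-trimethylundecyl]oxirane F2 as a mixture of epimers at the oxirane carbon. Hydrolytic kinetic resolution with [Co(salen*)(OAc)] (trivalent cobalt; salen* = N,N'-bis(3,5-di-tert-butylsalicylidene)-trans-1,2-cyclohexanediamine dianion, antipode chosen to spare the 2S epimer) and 0.55 equiv water should leave (2S)-2-[(2R,6R)-2,6,10-trimethylundecyl]oxirane F3. Lithium acetylide–ethylenediamine in DMSO opens F3 at its CH2 to (4S,6R,10R)-6,10,14-trimethylpentadec-1-yn-4-ol F4, which already holds the C5' centre. F4 is silylated (TBSCl, imidazole) to the silyl ether F5. Arene 6 is chloromethylated ((CH2O)n, HCl, AcOH; Blanc reaction) to 2-(chloromethyl)-1,4-dimethoxy-3-methylnaphthalene F6. Zirconium-catalysed syn carboalumination of F5 (AlMe3, Cp2ZrCl2, CH2Cl2; Negishi carboalumination) gives the E alkenylalane F7. F7 is coupled in the same flask with F6 under Pd(PPh3)4 (zerovalent palladium) with retention of alkene geometry to the silyl ether F8 of 17. Bu4NF in THF then gives 17.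

2. Step 7 (palladium-catalysed borylation). Syn–anti isomerisation of the 2-methyl-substituted π-allylpalladium intermediate may erode the E geometry, boron may be delivered to the internal terminus, or 13 may couple with unreacted 11 (allyl–allyl homocoupling).
Fallback (C–B bond by a 1,2-hydride shift, no π-allyl metal species): it sets out from alcohol 10 and rejoins the route at boronate 13. Alcohol 10 is carbamoylated (i-Pr2NCOCl, Et3N) to (2E)-4-(1,4-dimethoxy-3-methylnaphthalen-2-yl)-2-methylbut-2-enyl N,N-diisopropylcarbamate F9. Carbamate-directed α-lithiation (s-BuLi, TMEDA, Et2O, −78 °C) gives the α-lithio allylic carbamate F10. F10 is trapped with pinacolborane to the hydridoboronate complex F11, and on warming hydride migrates from boron to carbon with loss of the carbamate (lithiation–borylation with pinacolborane), which gives 13 with the alkene geometry of 10.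

3. Step 5 (copper-catalysed SN2' arylation of isoprene monoxide). Direct opening at the primary oxirane carbon may compete with the SN2' path, the E selectivity may be incomplete, or the hindered bromide may be slow to form the Grignard reagent.
Fallback (alkene geometry set by allylic oxidation in place of oxirane opening): it sets out from bromide 7 and rejoins the route at alcohol 10. The Grignard reagent 9 is alkylated with prenyl bromide (CuI cat., THF, 0 °C) to 1,4-dimethoxy-2-methyl-3-(3-methylbut-2-enyl)naphthalene F12. Allylic oxidation with SeO2 (cat.) and t-BuOOH in CH2Cl2, which attacks the E methyl group at the more substituted alkene terminus, followed by NaBH4 to reduce any enal, then gives 10.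

**Further compounds**
F1 | step 8 | (3R,7R)-3,7,11-trimethyldodecanal | O=CC[C@H](C)CCC[C@H](C)CCCC(C)C
F2 | step 8 | 2-[(2R,6R)-2,6,10-trimethylundecyl]oxirane, mixture of epimers at the oxirane carbon | C1OC1C[C@H](C)CCC[C@H](C)CCCC(C)C
F3 | step 8 | (2S)-2-[(2R,6R)-2,6,10-trimethylundecyl]oxirane | C1O[C@H]1C[C@H](C)CCC[C@H](C)CCCC(C)C
F4 | step 8 | (4S,6R,10R)-6,10,14-trimethylpentadec-1-yn-4-ol | C#CC[C@@H](O)C[C@H](C)CCC[C@H](C)CCCC(C)C
F5 | step 8 | tert-butyldimethyl{[(4S,6R,10R)-6,10,14-trimethylpentadec-1-yn-4-yl]oxy}silane | C#CC[C@@H](O[Si](C)(C)C(C)(C)C)C[C@H](C)CCC[C@H](C)CCCC(C)C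
F6 | step 8 | 2-(chloromethyl)-1,4-dimethoxy-3-methylnaphthalene | COc1c(C)c(CCl)c(OC)c2ccccc12
F7 | step 8 | [(1E,4S,6R,10R)-4-(tert-butyldimethylsilyloxy)-2,6,10,14-tetramethylpentadec-1-enyl]dimethylalumane, formed in the flask | C[Al](C)/C=C(\C)C[C@@H](O[Si](C)(C)C(C)(C)C)C[C@H](C)CCC[C@H](C)CCCC(C)C
F8 | step 8 | tert-butyl{[(2E,5S,7R,11R)-1-(1,4-dimethoxy-3-methylnaphthalen-2-yl)-3,7,11,15-tetramethylhexadec-2-en-5-yl]oxy}dimethylsilane | COc1c(C)c(C/C=C(\C)C[C@@H](O[Si](C)(C)C(C)(C)C)C[C@H](C)CCC[C@H](C)CCCC(C)C)c(OC)c2ccccc12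
F9 | step 7 | (2E)-4-(1,4-dimethoxy-3-methylnaphthalen-2-yl)-2-methylbut-2-enyl N,N-diisopropylcarbamate | COc1c(C)c(C/C=C(\C)COC(=O)N(C(C)C)C(C)C)c(OC)c2ccccc12
F10 | step 7 | (2E)-4-(1,4-dimethoxy-3-methylnaphthalen-2-yl)-1-lithio-2-methylbut-2-enyl N,N-diisopropylcarbamate, TMEDA complex, formed in the flask | COc1c(C)c(C/C=C(\C)C([Li])OC(=O)N(C(C)C)C(C)C)c(OC)c2ccccc12
F11 | step 7 | lithium hydridoboronate complex from F10 and pinacolborane, formed in the flask | [Li+].COc1c(C)c(C/C=C(\C)C(OC(=O)N(C(C)C)C(C)C)[BH-]2OC(C)(C)C(C)(C)O2)c(OC)c2ccccc12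
F12 | step 5 | 1,4-dimethoxy-2-methyl-3-(3-methylbut-2-enyl)naphthalene | COc1c(C)c(CC=C(C)C)c(OC)c2ccccc12
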